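**Strategy.** The route rests on the C2–C3 bond of the flavanone unit. Because C2 is a benzylic carbon bound to O1 and to the 4-oxygenated B ring, it is traced back to the CH2 of a 4-(benzyloxy)benzyl ether on the phloroglucinol A ring. A chiral Rh(II) carbene at C3, generated from α-diazo ketone 8 that already carries the complete apigenin unit, inserts into one enantiotopic C2–H bond; this closes the dihydropyranone ring (C4, C4a, C8a, O1, C2, C3) and sets C2, and C3 settles trans by enolisation. The two ortho ethers of the A ring are equivalent, so either gives the same ring, and the unused one ends as 5-OH.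

Key step: step 6

Remark: by CIP analysis of the target SMILES the flavanone stereocentres are 2S,3R (2,3-trans). Locants without primes refer to the flavanone unit, doubly primed locants to the flavone unit.

Remark: the sense of induction of the Rh(II) catalyst on this substrate is to be fixed in a pilot run; both catalyst antipodes are available, and Rh2(PTTL)4 is defined as the one that gives 2S.

**Step 1**
Reactants: 1 apigenin
Product: 2 5,7-bis(benzyloxy)-2-[4-(benzyloxy)phenyl]-4H-chromen-4-one
Conditions: BnBr (4 equiv), K2CO3, DMF, 80 °C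
Reagents that add atoms: benzyl bromide, BrCc1ccccc1
Why: Threefold Williamson etherification; excess bromide and heat in DMF are needed to alkylate the chelated 5-OH as well.

**Step 2**
Reactants: 2 5,7-bis(benzyloxy)-2-[4-(benzyloxy)phenyl]-4H-chromen-4-one
Product: 4 5,7-bis(benzyloxy)-2-[4-(benzyloxy)phenyl]-3-iodo-4H-chromen-4-one, via 3-lithioflavone 3 (not isolated)
Conditions: LDA, THF, −78 °C; then I2, −78 °C to rt
Reagents that add atoms: iodine, II
Why: Deprotonative iodination: the vinylic C3''–H next to the chromone carbonyl is lithiated by LDA at low temperature and quenched with iodine, so the site is fixed by acidity and not by the nucleophilicity of the dialkoxy A ring.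

**Step 3**
Reactants: 5 1-(2,4,6-trihydroxyphenyl)ethan-1-one
Product: 6 1-(2,4,6-tris{[4-(benzyloxy)phenyl]methoxy}phenyl)ethan-1-one
Conditions: 4-(benzyloxy)benzyl chloride (3.3 equiv), K2CO3, KI (cat.), DMF, 70 °C
Reagents that add atoms: 4-(benzyloxy)benzyl chloride, ClCc1ccc(OCc2ccccc2)cc1
Why: Threefold Williamson etherification with the commercial benzylic chloride, in which the acyl group lowers ring nucleophilicity and so disfavours C-alkylation and heating in DMF drives alkylation of both chelated ortho hydroxyls; one of the two equivalent ortho groups later supplies C2 and the B ring, the other two serve as protecting groups.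

**Step 4**
Reactants: 6 1-(2,4,6-tris{[4-(benzyloxy)phenyl]methoxy}phenyl)ethan-1-one; 4 5,7-bis(benzyloxy)-2-[4-(benzyloxy)phenyl]-3-iodo-4H-chromen-4-one
Product: 7 5,7-bis(benzyloxy)-2-[4-(benzyloxy)phenyl]-3-[2-oxo-2-(2,4,6-tris{[4-(benzyloxy)phenyl]methoxy}phenyl)ethyl]-4H-chromen-4-one
Conditions: Pd2(dba)3 (cat.), Xantphos (cat.), K3PO4, toluene, 90 °C
Reagents that add atoms: none
Why: Palladium-catalysed α-arylation of a methyl ketone enolate (Buchwald–Hartwig type) with the alkenyl iodide; the weak base spares the flavone, and the more acidic product rests as its enolate, which should suppress a second arylation.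

**Step 5**
Reactants: 7 flavon-3-ylmethyl ketone
Product: 8 5,7-bis(benzyloxy)-2-[4-(benzyloxy)phenyl]-3-[1-diazo-2-oxo-2-(2,4,6-tris{[4-(benzyloxy)phenyl]methoxy}phenyl)ethyl]-4H-chromen-4-one
Conditions: p-ABSA, DBU, MeCN–CH2Cl2, 0 °C to rt; product kept cold and used promptly
Reagents that add atoms: 4-acetamidobenzenesulfonyl azide (p-ABSA), CC(=O)Nc1ccc(cc1)S(=O)(=O)N=[N+]=[N-]
Why: Regitz diazo transfer, which works directly on α-aryl-type ketones because the methylene between the carbonyl and the chromenyl carbon is acidic enough for DBU.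

**Step 6**
Reactants: 8 α-diazo ketone
Product: 10 (2S,3R)-3-{5,7-bis(benzyloxy)-2-[4-(benzyloxy)phenyl]-4-oxo-4H-chromen-3-yl}-2-[4-(benzyloxy)phenyl]-5,7-bis{[4-(benzyloxy)phenyl]methoxy}-2,3-dihydro-4H-chromen-4-one, via cis-(2S,3S) epimer 9 (not isolated)
Conditions: 8 added slowly to Rh2(PTTL)4 (1 mol %, the enantiomer that delivers 2S), toluene, 0 °C to rt; then Et3N (0.2 equiv), rt
Reagents that add atoms: none
Why: Rh(II) takes N2 from 8 to give an electrophilic carbene at C3, flanked by the acceptor ketone (C4) and the donor chromen-3-yl group, which inserts in a concerted, hydride-transfer-like three-centre step into a C–H bond of the ortho ArCH2–O group, so that C2–C3 forms and that CH2 becomes C2 with its 4-oxygenated aryl group. The closest known reaction type is the enantioselective Rh(II)-carboxylate-catalysed intramolecular C–H insertion of o-alkoxyaryl α-diazo ketones to chroman-4-ones, and of α-aryl-α-diazo ketones in general. The dihydropyranone ring closes by 1,6-C–H insertion through a six-membered transition state; no five-membered C–H alternative exists because the fifth atom is O1. C2 is set by the chiral catalyst, which distinguishes the enantiotopic benzylic hydrogens (replacement of the pro-S hydrogen with retention gives 2S), and C3 is set under thermodynamic control, the cis epimer 9 being equilibrated through the enol by catalytic Et3N to the diequatorial trans isomer, conditions chosen to be too mild for retro-oxa-Michael opening at C2. The step needs C–H insertion to win over oxonium ylide formation with [1,2]-benzyl shift, over attack on the flavone B ring and over the remote 5''-OCH2Ph group; the doubly activated C–H bond (α to oxygen, 4-alkoxybenzylic), the low basicity of an aryl ether oxygen conjugated to the ketone, the stabilised donor/acceptor carbene and the six-membered geometry should secure this. Site selectivity is no issue because the two ortho ethers of the phloroglucinol ring are equivalent by rotation and the para ether is out of reach.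

**Step 7**
Reactants: 10 protected biflavonoid
Product: 11 (2S,3R)-3-[5,7-dihydroxy-2-(4-hydroxyphenyl)-4-oxo-4H-chromen-3-yl]-5,7-dihydroxy-2-(4-hydroxyphenyl)-2,3-dihydro-4H-chromen-4-one
Conditions: H2 (1 atm), 10% Pd/C, THF–MeOH, rt, stopped on full conversion
Reagents that add atoms: none
Why: Hydrogenolysis of the four benzyl ethers and the two 4-(benzyloxy)benzyl ethers under neutral conditions, which should leave C2 and C3 untouched; the cyclic benzylic C2–O1 bond and the tetrasubstituted flavone alkene react more slowly.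

**Compound list**

1 | apigenin | O=c1cc(-c2ccc(O)cc2)oc2cc(O)cc(O)c12 | starting material
2 | 5,7-bis(benzyloxy)-2-[4-(benzyloxy)phenyl]-4H-chromen-4-one | O=c1cc(-c2ccc(OCc3ccccc3)cc2)oc2cc(OCc3ccccc3)cc(OCc3ccccc3)c12 | intermediate
3 | 3-lithio derivative of 2 | [Li]c1c(-c2ccc(OCc3ccccc3)cc2)oc2cc(OCc3ccccc3)cc(OCc3ccccc3)c2c1=O | intermediate (not isolated)
4 | 5,7-bis(benzyloxy)-2-[4-(benzyloxy)phenyl]-3-iodo-4H-chromen-4-one | O=c1c(I)c(-c2ccc(OCc3ccccc3)cc2)oc2cc(OCc3ccccc3)cc(OCc3ccccc3)c12 | intermediate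
5 | 1-(2,4,6-trihydroxyphenyl)ethan-1-one | CC(=O)c1c(O)cc(O)cc1O | starting material
6 | 1-(2,4,6-tris{[4-(benzyloxy)phenyl]methoxy}phenyl)ethan-1-one | CC(=O)c1c(OCc2ccc(OCc3ccccc3)cc2)cc(OCc2ccc(OCc3ccccc3)cc2)cc1OCc1ccc(OCc2ccccc2)cc1 | intermediate
7 | 5,7-bis(benzyloxy)-2-[4-(benzyloxy)phenyl]-3-[2-oxo-2-(2,4,6-tris{[4-(benzyloxy)phenyl]methoxy}phenyl)ethyl]-4H-chromen-4-one | O=C(Cc1c(-c2ccc(OCc3ccccc3)cc2)oc2cc(OCc3ccccc3)cc(OCc3ccccc3)c2c1=O)c1c(OCc2ccc(OCc3ccccc3)cc2)cc(OCc2ccc(OCc3ccccc3)cc2)cc1OCc1ccc(OCc2ccccc2)cc1 | intermediate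
8 | 5,7-bis(benzyloxy)-2-[4-(benzyloxy)phenyl]-3-[1-diazo-2-oxo-2-(2,4,6-tris{[4-(benzyloxy)phenyl]methoxy}phenyl)ethyl]-4H-chromen-4-one | O=C(C(=[N+]=[N-])c1c(-c2ccc(OCc3ccccc3)cc2)oc2cc(OCc3ccccc3)cc(OCc3ccccc3)c2c1=O)c1c(OCc2ccc(OCc3ccccc3)cc2)cc(OCc2ccc(OCc3ccccc3)cc2)cc1OCc1ccc(OCc2ccccc2)cc1 | intermediate
9 | (2S,3S)-cis epimer of 10 | O=C1c2c(OCc3ccc(OCc4ccccc4)cc3)cc(OCc3ccc(OCc4ccccc4)cc3)cc2O[C@H](c2ccc(OCc3ccccc3)cc2)[C@@H]1c1c(-c2ccc(OCc3ccccc3)cc2)oc2cc(OCc3ccccc3)cc(OCc3ccccc3)c2c1=O | intermediate (not isolated)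
10 | (2S,3R)-3-{5,7-bis(benzyloxy)-2-[4-(benzyloxy)phenyl]-4-oxo-4H-chromen-3-yl}-2-[4-(benzyloxy)phenyl]-5,7-bis{[4-(benzyloxy)phenyl]methoxy}-2,3-dihydro-4H-chromen-4-one | O=C1c2c(OCc3ccc(OCc4ccccc4)cc3)cc(OCc3ccc(OCc4ccccc4)cc3)cc2O[C@H](c2ccc(OCc3ccccc3)cc2)[C@H]1c1c(-c2ccc(OCc3ccccc3)cc2)oc2cc(OCc3ccccc3)cc(OCc3ccccc3)c2c1=O | intermediate
11 | (2S,3R)-3-[5,7-dihydroxy-2-(4-hydroxyphenyl)-4-oxo-4H-chromen-3-yl]-5,7-dihydroxy-2-(4-hydroxyphenyl)-2,3-dihydro-4H-chromen-4-one | O=C1c2c(O)cc(O)cc2O[C@H](c2ccc(O)cc2)[C@H]1c1c(-c2ccc(O)cc2)oc2cc(O)cc(O)c2c1=O | target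

**Totals.** Total step count: 7. Longest linear sequence: 6 steps (steps 1, 2, 4, 5, 6, 7).

**Steps most likely to fail**

Step 6. The carbene may be diverted by capture at the ortho ether oxygen followed by [1,2]-benzyl shift, or by attack on the flavone B ring. The discrimination of the enantiotopic hydrogens may also be poor. The fallback closes the ring at O1–C2 instead and sets out from ketone 7. Knoevenagel condensation with 4-(benzyloxy)benzaldehyde (piperidine, AcOH, toluene, reflux with water removal) should give the fully protected α-(flavon-3-yl)chalcone F1 as an E/Z mixture. MgBr2·OEt2 (CH2Cl2–Et2O, 0 °C) should remove one of the two equivalent ortho 4-(benzyloxy)benzyl groups through chelation to the ketone and give the 2'-hydroxychalcone F2. A bifunctional cinchona-alkaloid thiourea (quinidine- or quinine-derived, 10 mol %, toluene, −25 °C) should then catalyse the enantioselective 6-endo-trig oxa-Michael addition, with C3 protonated trans. The route is rejoined at 10.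

Step 4. Slow oxidative addition or reductive elimination at the hindered alkenyl iodide, reductive loss of iodine, or base-induced degradation at 90 °C may prevent the α-arylation. The fallback sets out from 6 (with 4) and reverses the order of diazo installation and C–C coupling. Detrifluoroacetylative diazo transfer (LiHMDS, CF3CO2CH2CF3, THF, −78 °C, to the trifluoroacetyl diketone F3, not isolated; then MsN3, Et3N, H2O, MeCN) should give the diazomethyl ketone F4. Palladium-catalysed C–H arylation of this acceptor diazo compound with 4 (Pd(PPh3)4, Ag2CO3, Et3N, toluene, rt), which retains the diazo group, comes back to the route at 8 and bypasses 7.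

Step 7. Hydrogenolytic opening of the cyclic benzylic C2–O1 bond or saturation of the flavone C2''=C3'' bond may set in before all eight benzylic C–O bonds are cleaved. The fallback sets out from 10 and replaces reduction by Lewis-acid dealkylation. BCl3 with pentamethylbenzene as cation scavenger (CH2Cl2, −78 °C) should cleave the benzyl and 4-(benzyloxy)benzyl aryl ethers without hydrogen and give 11 directly; no new compound is made on the way (F0).

**Further compounds**

F1 | step 6 | 5,7-bis(benzyloxy)-2-[4-(benzyloxy)phenyl]-3-[1-[4-(benzyloxy)phenyl]-3-oxo-3-(2,4,6-tris{[4-(benzyloxy)phenyl]methoxy}phenyl)prop-1-en-2-yl]-4H-chromen-4-one (E/Z mixture) | O=C(C(=Cc1ccc(OCc2ccccc2)cc1)c1c(-c2ccc(OCc3ccccc3)cc2)oc2cc(OCc3ccccc3)cc(OCc3ccccc3)c2c1=O)c1c(OCc2ccc(OCc3ccccc3)cc2)cc(OCc2ccc(OCc3ccccc3)cc2)cc1OCc1ccc(OCc2ccccc2)cc1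
F2 | step 6 | 2'-hydroxychalcone: F1 with one ortho 4-(benzyloxy)benzyl ether of the trioxygenated ring replaced by OH (E/Z mixture) | O=C(C(=Cc1ccc(OCc2ccccc2)cc1)c1c(-c2ccc(OCc3ccccc3)cc2)oc2cc(OCc3ccccc3)cc(OCc3ccccc3)c2c1=O)c1c(O)cc(OCc2ccc(OCc3ccccc3)cc2)cc1OCc1ccc(OCc2ccccc2)cc1
F3 | step 4 | 4,4,4-trifluoro-1-(2,4,6-tris{[4-(benzyloxy)phenyl]methoxy}phenyl)butane-1,3-dione | O=C(CC(=O)C(F)(F)F)c1c(OCc2ccc(OCc3ccccc3)cc2)cc(OCc2ccc(OCc3ccccc3)cc2)cc1OCc1ccc(OCc2ccccc2)cc1
F4 | step 4 | 2-diazo-1-(2,4,6-tris{[4-(benzyloxy)phenyl]methoxy}phenyl)ethan-1-one | [N-]=[N+]=CC(=O)c1c(OCc2ccc(OCc3ccccc3)cc2)cc(OCc2ccc(OCc3ccccc3)cc2)cc1OCc1ccc(OCc2ccccc2)cc1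
F0 | step 7 | none | none
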